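**Retrosynthetic overview**
- The strategy rests on the carbocycle C1 (quaternary: CH3 and the styryl carbon)–C2H2–C3H2–C4(CH3)=C5H–C6H(coumarin-6-yl), with the C6 aryl cis to the C1 methyl.
- The E-styryl C=C is cut by a Heck disconnection into a C1-vinyl compound and 6-bromo-7-methoxycoumarin; the vinyl group comes from a C1 formyl group. A Heck closure fixes the E geometry and spares the two lactones a strongly basic benzylic ylide.
- The C4=C5 alkene is traced to an allylsilane (Si on C5, alkene C3=C4) by SE2′ protodesilylation.
- C1–C2 and C5–C6 are cut together: catalytic enantioselective Diels–Alder of (E)-3-(coumarin-6-yl)-2-methylacrolein with (E)-1-trimethylsilyl-2-methylbuta-1,3-diene (from 3-methyl-3-sulfolene).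
- Ring order: the coumarin pyranone ring first (step 2; one bromocoumarin serves both aryl units), the cyclohexene second (step 7).

Key step: step 7

Assumption: both phosphoranes, 3-methyl-3-sulfolene and (R)-o-tolyl-CBS-oxazaborolidine are bought; the sense of induction in step 7 is assigned from the formyl C–H···O binding model of oxazaborolidinium catalysts, and the (S)-catalyst would be used if correlation of 11 showed the opposite sense.

**Step 1**
Reactants: 1 2-hydroxy-4-methoxybenzaldehyde
Product: 2 5-bromo-2-hydroxy-4-methoxybenzaldehyde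
Conditions: Br2, NaOAc, AcOH, rt
Reagents that add atoms: bromine BrBr
Why: Electrophilic aromatic bromination goes to C5, para to the phenol and ortho to the methoxy group, because C3 is flanked by two substituents.

**Step 2**
Reactants: 2 5-bromo-2-hydroxy-4-methoxybenzaldehyde
Product: 4 6-bromo-7-methoxy-2H-chromen-2-one, via ethyl 5-bromo-2-hydroxy-4-methoxycinnamate 3 (not isolated)
Conditions: Ph3P=CHCO2Et, PhNEt2, reflux
Reagents that add atoms: ethyl (triphenylphosphoranylidene)acetate CCOC(=O)C=P(c1ccccc1)(c1ccccc1)c1ccccc1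
Why: Wittig olefination with the stabilised ylide gives the o-hydroxycinnamate, which at this temperature isomerises about the C=C bond and lactonises with loss of ethanol (Wittig–lactonisation coumarin synthesis).

**Step 3**
Reactants: 4 6-bromo-7-methoxy-2H-chromen-2-one
Product: 5 7-methoxy-2-oxo-2H-chromene-6-carbaldehyde
Conditions: Pd(OAc)2 (cat.), di(1-adamantyl)-n-butylphosphine, CO/H2 (1:1, 5 bar), TMEDA, toluene, 100 °C
Reagents that add atoms: carbon monoxide [C-]#[O+]
Why: Palladium-catalysed reductive carbonylation (formylation) of an aryl bromide proceeds by oxidative addition, CO insertion and hydrogenolysis of the acyl-palladium species, and should leave the lactone and its C3=C4 bond untouched.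

**Step 4**
Reactants: 5 7-methoxy-2-oxo-2H-chromene-6-carbaldehyde
Product: 6 (E)-3-(7-methoxy-2-oxo-2H-chromen-6-yl)-2-methylprop-2-enal
Conditions: Ph3P=C(CH3)CHO, toluene, 100 °C
Reagents that add atoms: 2-(triphenylphosphoranylidene)propanal CC(C=O)=P(c1ccccc1)(c1ccccc1)c1ccccc1
Why: Wittig olefination with the stabilised α-methyl formyl ylide is E-selective (aryl trans to CHO) and runs under neutral conditions that the lactone tolerates.

**Step 5**
Reactants: 7 3-methyl-2,5-dihydrothiophene 1,1-dioxide (3-methyl-3-sulfolene)
Product: 8 (±)-3-methyl-2-(trimethylsilyl)-2,5-dihydrothiophene 1,1-dioxide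
Conditions: TMSCl, then LiHMDS (added last), THF, −78 °C
Reagents that add atoms: chlorotrimethylsilane C[Si](C)(C)Cl
Why: Deprotonation α to the sulfone with in situ C-silylation should favour C2, because the allyl anion then carries charge on the unsubstituted C4 and not on the methyl-bearing carbon, and the in situ quench outruns ring opening of the sulfolenyl anion.

**Step 6**
Reactants: 8 (±)-3-methyl-2-(trimethylsilyl)-2,5-dihydrothiophene 1,1-dioxide
Product: 9 (E)-trimethyl(2-methylbuta-1,3-dien-1-yl)silane
Conditions: neat, NaHCO3 (cat.), 130–140 °C, diene distilled out under reduced pressure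
Reagents that add atoms: none
Why: Thermal cheletropic extrusion of SO2 is disrotatory and turns the C2 silyl group outward, which should give the E-1-silyl diene (silyl cis to the methyl, trans to the vinyl).

**Step 7**
Reactants: 6 (E)-3-(7-methoxy-2-oxo-2H-chromen-6-yl)-2-methylprop-2-enal; 9 (E)-trimethyl(2-methylbuta-1,3-dien-1-yl)silane
Product: 10 (1S,5S,6R)-6-(7-methoxy-2-oxo-2H-chromen-6-yl)-1,4-dimethyl-5-(trimethylsilyl)cyclohex-3-ene-1-carbaldehyde
Conditions: (R)-o-tolyl-CBS-oxazaborolidine (20 mol%), AlBr3 (16 mol%), 9 (3 equiv), CH2Cl2, −40 → −20 °C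
Reagents that add atoms: none
Why: Lewis-acid-catalysed Diels–Alder reaction: the AlBr3-activated oxazaborolidine binds the formyl oxygen of 6 (s-trans enal, formyl C–H···O contact to the ring oxygen) and lowers its LUMO, and diene 9 adds in a concerted, asynchronous, suprafacial [4+2] that forms C5–C6 and C1–C2 and so closes the six-membered carbocycle by intermolecular cycloaddition. The closest known reactions are oxazaborolidinium-catalysed cycloadditions of 2-methylacrolein and of (E)-2-methylbut-2-enal with acyclic dienes. C1 is set by the catalyst, whose phenyl group covers the Re face at the α-carbon so that the diene adds to the Si face; C6 follows from C1 because suprafacial addition carries the E geometry of 6 into the trans aryl/formyl, cis aryl/methyl relationship. C5 results from the endo/exo preference (formyl-endo drawn), and either epimer serves because step 8 removes this centre. The regiochemistry needed, silyl terminus to the aryl-bearing carbon, is secured by the C2 methyl of the diene (methyl 1,4 to the formyl-bearing carbon) and reinforced by β-silyl stabilisation of the charge developing on the methyl-bearing carbon. Any Z-diene cannot reach the s-cis conformation and should stay out of the reaction.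

**Step 8**
Reactants: 10 (1S,5S,6R)-6-(7-methoxy-2-oxo-2H-chromen-6-yl)-1,4-dimethyl-5-(trimethylsilyl)cyclohex-3-ene-1-carbaldehyde
Product: 11 (1S,2R)-2-(7-methoxy-2-oxo-2H-chromen-6-yl)-1,4-dimethylcyclohex-3-ene-1-carbaldehyde
Conditions: CF3CO2H, CH2Cl2, −20 → 0 °C
Reagents that add atoms: none
Why: SE2′ protodesilylation of the allylsilane: protonation at C3 gives the tertiary β-silyl cation at C4, and loss of silicon from C5 places the alkene at C4=C5, while the quaternary C1 and the C6 centre are not touched.

**Step 9**
Reactants: 11 (1S,2R)-2-(7-methoxy-2-oxo-2H-chromen-6-yl)-1,4-dimethylcyclohex-3-ene-1-carbaldehyde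
Product: 12 7-methoxy-6-[(1S,6R)-6-ethenyl-3,6-dimethylcyclohex-2-en-1-yl]-2H-chromen-2-one
Conditions: Ph3PCH3Br, KHMDS, THF, 0 °C; then 11, −78 → 0 °C
Reagents that add atoms: methyltriphenylphosphonium bromide C[P+](c1ccccc1)(c1ccccc1)c1ccccc1.[Br-]
Why: Wittig methylenation: the non-stabilised ylide, used in slight excess at low temperature, should add to the aldehyde much faster than to the lactone, and the α-quaternary aldehyde cannot epimerise.

**Step 10**
Reactants: 12 7-methoxy-6-[(1S,6R)-6-ethenyl-3,6-dimethylcyclohex-2-en-1-yl]-2H-chromen-2-one; 4 6-bromo-7-methoxy-2H-chromen-2-one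
Product: 13 7-methoxy-6-[(E)-2-[(1R,2S)-2-(7-methoxy-2-oxo-2H-chromen-6-yl)-1,4-dimethylcyclohex-3-en-1-yl]ethenyl]-2H-chromen-2-one (CNP0415737.1)
Conditions: Pd(P(t-Bu)3)2 (5 mol%), Cy2NMe, dioxane, 80 °C
Reagents that add atoms: none
Why: Mizoroki–Heck reaction: the aryl-palladium species adds to the terminal vinyl carbon and syn-β-hydride elimination can use only the benzylic hydrogens, since the neighbouring carbon is quaternary, which gives the E-styryl alkene; the trisubstituted ring alkene and the coumarin C3=C4 bonds are much slower in carbopalladation.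

**Compound list**
1 | 2-hydroxy-4-methoxybenzaldehyde | COc1ccc(C=O)c(O)c1 | starting material
2 | 5-bromo-2-hydroxy-4-methoxybenzaldehyde | COc1cc(O)c(C=O)cc1Br | intermediate
3 | ethyl (E)-3-(5-bromo-2-hydroxy-4-methoxyphenyl)prop-2-enoate | CCOC(=O)/C=C/c1cc(Br)c(OC)cc1O | intermediate (not isolated)
4 | 6-bromo-7-methoxy-2H-chromen-2-one | COc1cc2oc(=O)ccc2cc1Br | intermediate
5 | 7-methoxy-2-oxo-2H-chromene-6-carbaldehyde | COc1cc2oc(=O)ccc2cc1C=O | intermediate
6 | (E)-3-(7-methoxy-2-oxo-2H-chromen-6-yl)-2-methylprop-2-enal | COc1cc2oc(=O)ccc2cc1/C=C(\C)C=O | intermediate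
7 | 3-methyl-2,5-dihydrothiophene 1,1-dioxide | CC1=CCS(=O)(=O)C1 | starting material
8 | (±)-3-methyl-2-(trimethylsilyl)-2,5-dihydrothiophene 1,1-dioxide | CC1=CCS(=O)(=O)C1[Si](C)(C)C | intermediate
9 | (E)-trimethyl(2-methylbuta-1,3-dien-1-yl)silane | C[Si](C)(C)/C=C(\C)C=C | intermediate
10 | (1S,5S,6R)-6-(7-methoxy-2-oxo-2H-chromen-6-yl)-1,4-dimethyl-5-(trimethylsilyl)cyclohex-3-ene-1-carbaldehyde | O=C[C@@]1(C)CC=C(C)[C@@H]([Si](C)(C)C)[C@@H]1c1cc2ccc(=O)oc2cc1OC | intermediate
11 | (1S,2R)-2-(7-methoxy-2-oxo-2H-chromen-6-yl)-1,4-dimethylcyclohex-3-ene-1-carbaldehyde | O=C[C@@]1(C)CCC(C)=C[C@@H]1c1cc2ccc(=O)oc2cc1OC | intermediate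
12 | 7-methoxy-6-[(1S,6R)-6-ethenyl-3,6-dimethylcyclohex-2-en-1-yl]-2H-chromen-2-one | C=C[C@@]1(C)CCC(C)=C[C@@H]1c1cc2ccc(=O)oc2cc1OC | intermediate
13 | 7-methoxy-6-[(E)-2-[(1R,2S)-2-(7-methoxy-2-oxo-2H-chromen-6-yl)-1,4-dimethylcyclohex-3-en-1-yl]ethenyl]-2H-chromen-2-one | COc1cc2oc(=O)ccc2cc1/C=C/[C@@]1(C)CCC(C)=C[C@@H]1c1cc2ccc(=O)oc2cc1OC | target

**Step count**
Total: 10 steps. Longest linear sequence: 8 steps (1, 2, 3, 4, 7, 8, 9, 10); steps 5 and 6 form the diene branch.

**Steps most likely to fail**

Step 7. The cycloaddition may be slow, because a β-aryl, α-methyl enal is a poor dienophile and the lactone carbonyl competes for the Lewis acid. Facial discrimination may be insufficient or inverted, and the vinylsilane may react stepwise at its ipso carbon with loss of silicon. The fallback sets out from 6 and 9 and returns at 11. The cycloaddition is run without asymmetric induction, with an excess of Me2AlCl in CH2Cl2 or thermally at 10–12 kbar, which should give 10 together with the (1R,5R,6S)-enantiomer of the cycloadduct F1. Protodesilylation as in step 8 then gives 11 together with the (1R,2S)-enantiomer of the aldehyde F2. Preparative chromatography on a chiral stationary phase separates the two, and the route continues from 11.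

Step 10. Carbopalladation at the neopentyl-type vinyl group may be slow, so that arylation of a coumarin C3=C4 bond or palladium hydride induced migration of the ring alkene competes. The fallback sets out from 5 and 11 and returns at 13. Aldehyde 5 is reduced with NaBH4 (MeOH/THF, 0 °C) to 6-(hydroxymethyl)-7-methoxy-2H-chromen-2-one F3. PBr3 (CH2Cl2, 0 °C) converts it into 6-(bromomethyl)-7-methoxy-2H-chromen-2-one F4. Heating with P(OEt)3 (Michaelis–Arbuzov reaction) gives diethyl [(7-methoxy-2-oxo-2H-chromen-6-yl)methyl]phosphonate F5. Horner–Wadsworth–Emmons olefination of 11 with the anion of this phosphonate (NaHMDS, THF, −78 → 0 °C) should give the E-alkene 13 directly, replacing steps 9 and 10.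

Step 3. Reductive loss of bromine may compete with CO insertion, or the catalyst may be deactivated, so that formylation stalls. The fallback sets out from 4 and returns at 5. Suzuki–Miyaura coupling of 4 with potassium vinyltrifluoroborate (PdCl2(dppf), Cs2CO3, THF/H2O, 80 °C) gives 6-ethenyl-7-methoxy-2H-chromen-2-one F6. Lemieux–Johnson cleavage (OsO4 cat., NaIO4, 2,6-lutidine, dioxane/H2O) of the styrene double bond, which is more electron-rich than the lactone-conjugated C3=C4 bond and should react first, gives 5.

**Further compounds**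
F1 | step 7 | (1R,5R,6S)-6-(7-methoxy-2-oxo-2H-chromen-6-yl)-1,4-dimethyl-5-(trimethylsilyl)cyclohex-3-ene-1-carbaldehyde | O=C[C@]1(C)CC=C(C)[C@H]([Si](C)(C)C)[C@H]1c1cc2ccc(=O)oc2cc1OC
F2 | step 7 | (1R,2S)-2-(7-methoxy-2-oxo-2H-chromen-6-yl)-1,4-dimethylcyclohex-3-ene-1-carbaldehyde | O=C[C@]1(C)CCC(C)=C[C@H]1c1cc2ccc(=O)oc2cc1OC
F3 | step 10 | 6-(hydroxymethyl)-7-methoxy-2H-chromen-2-one | COc1cc2oc(=O)ccc2cc1CO
F4 | step 10 | 6-(bromomethyl)-7-methoxy-2H-chromen-2-one | COc1cc2oc(=O)ccc2cc1CBr
F5 | step 10 | diethyl [(7-methoxy-2-oxo-2H-chromen-6-yl)methyl]phosphonate | CCOP(=O)(OCC)Cc1cc2ccc(=O)oc2cc1OC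
F6 | step 3 | 6-ethenyl-7-methoxy-2H-chromen-2-one | C=Cc1cc2ccc(=O)oc2cc1OC
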